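**Retrosynthetic overview**
- The (E)-allylic alcohol on ring B comes from an aryl aldehyde by Wittig olefination and hydride reduction; the same hydride frees the ring A phenol.
- C9 (CH2OH) comes from a vinyl group by ozonolysis with borohydride work-up.
- Key C7–C8 bond: the oxygen-bearing C8 is used as a nucleophile (an α-aryloxy carbanion equivalent, delivered as a (Z)-γ-aryloxyallyl-diisopinocampheylborane that already carries the ring B aryl ether) and adds to the ring A aldehyde carbon. Both stereocentres are set in this step.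
- Both benzene rings come preformed from syringaldehyde. No ring of the target is built; the only ring made is a temporary dioxolane on ring B.

Assumption: the SMILES is the threo (7R,8R) isomer; "(−)-Ipc2BOMe" is the reagent made from (+)-α-pinene.

**Step 1**
Reactants: 1 syringaldehyde (4-hydroxy-3,5-dimethoxybenzaldehyde); 2 allyl bromide
Product: 3 4-(allyloxy)-3,5-dimethoxybenzaldehyde
Conditions: K2CO3, DMF, 60 °C
Reagents that add atoms: none
Why: Williamson ether synthesis; the phenoxide displaces bromide from the allylic halide, and no stereocentre is involved.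

**Step 2**
Reactants: 3 4-(allyloxy)-3,5-dimethoxybenzaldehyde
Product: 4 2-[4-(allyloxy)-3,5-dimethoxyphenyl]-1,3-dioxolane
Conditions: HOCH2CH2OH, p-TsOH (cat.), toluene, reflux, Dean–Stark
Reagents that add atoms: ethylene glycol, OCCO
Why: Acetalisation masks the ring B aldehyde against s-BuLi and the allylborane; a cyclic acetal is chosen because it resists BF3·OEt2 at −78 °C better than a dimethyl acetal, and Claisen rearrangement is blocked by the two ortho methoxy groups.

**Step 3**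
Reactants: 1 syringaldehyde
Product: 5 4-formyl-2,6-dimethoxyphenyl pivalate
Conditions: PivCl, Et3N, DMAP (cat.), CH2Cl2, 0 °C → rt
Reagents that add atoms: pivaloyl chloride, CC(C)(C)C(Cl)=O
Why: DMAP-catalysed O-acylation; the hindered aryl pivalate keeps the aldehyde electrophilic, survives the buffered peroxide and borohydride work-ups, and is removed by the hydride used in the last step.

**Step 4**
Reactants: 4 2-[4-(allyloxy)-3,5-dimethoxyphenyl]-1,3-dioxolane; 5 4-formyl-2,6-dimethoxyphenyl pivalate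
Product: 10 4-[(1R,2R)-2-{4-(1,3-dioxolan-2-yl)-2,6-dimethoxyphenoxy}-1-hydroxybut-3-en-1-yl]-2,6-dimethoxyphenyl pivalate, via allyllithium 6 (not isolated), via borate 7 (not isolated), via allylborane 8 (not isolated), via borinate 9 (not isolated)
Conditions: 4 (1.1 equiv), s-BuLi, THF, −78 °C; (−)-Ipc2BOMe, −78 °C; BF3·OEt2 (1.1 equiv), −78 °C; 5 (0.9 equiv), −78 °C, 4 h; then NaH2PO4/Na2HPO4 buffer (pH 7), H2O2, 0 °C → rt
Reagents that add atoms: none
Why: Brown (Z)-γ-alkoxyallylboration (precedented for allyl p-methoxyphenyl ether, here with the full ring B aryloxy group): the oxygen-bearing allylic carbon of 4, made nucleophilic by deprotonation and γ-borylation, adds to the Si face of 5 through a closed chair transition state, where the (Z)-enol ether geometry gives the syn (threo) relationship and the isopinocampheyl groups from (+)-α-pinene give the (1R,2R) enantiomer.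

**Step 5**
Reactants: 10 4-[(1R,2R)-2-{4-(1,3-dioxolan-2-yl)-2,6-dimethoxyphenoxy}-1-hydroxybut-3-en-1-yl]-2,6-dimethoxyphenyl pivalate
Product: 13 4-[(1R,2R)-2-(4-formyl-2,6-dimethoxyphenoxy)-1,3-dihydroxypropyl]-2,6-dimethoxyphenyl pivalate, via hydroxy aldehyde 11 (not isolated), via diol acetal 12 (not isolated)
Conditions: O3, CH2Cl2/MeOH 3:1, −78 °C (Sudan Red 7B end point); NaBH4, −78 → 0 °C; concentrate; 1 M aq. HCl/THF, rt, 30 min
Reagents that add atoms: ozone, [O-][O+]=O; water, O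
Why: Ozonolysis of the only alkene with reductive NaBH4 work-up turns the vinyl group into C9H2OH, the transient α-aryloxy-β-hydroxy aldehyde being reduced cold before it can epimerise or undergo retro-aldol cleavage, and the acidic work-up hydrolyses the electron-rich aryl dioxolane; no new stereocentre is formed.

**Step 6**
Reactants: 13 4-[(1R,2R)-2-(4-formyl-2,6-dimethoxyphenoxy)-1,3-dihydroxypropyl]-2,6-dimethoxyphenyl pivalate; 14 ethyl (triphenylphosphoranylidene)acetate
Product: 16 (1R,2R)-1-(4-hydroxy-3,5-dimethoxyphenyl)-2-{4-[(E)-3-hydroxyprop-1-en-1-yl]-2,6-dimethoxyphenoxy}propane-1,3-diol (target), via enoate 15 (not isolated)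
Conditions: 14 (1.3 equiv), CH2Cl2, rt; then i-Bu2AlH (about 10 equiv), toluene, −78 → 0 °C; aq. KNaC4H4O6
Reagents that add atoms: none
Why: Wittig olefination with a stabilised ylide gives the (E)-cinnamate, and i-Bu2AlH then reduces the enoate 1,2 to the (E)-allylic alcohol (the standard monolignol reduction) and cleaves the aryl pivalate in the same pot; the stereocentres are remote from any enolisable position.

**Compound list**
1 | syringaldehyde (4-hydroxy-3,5-dimethoxybenzaldehyde) | COc1cc(C=O)cc(OC)c1O | starting material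
2 | allyl bromide | C=CCBr | starting material
3 | 4-(allyloxy)-3,5-dimethoxybenzaldehyde | C=CCOc1c(OC)cc(C=O)cc1OC | intermediate
4 | 2-[4-(allyloxy)-3,5-dimethoxyphenyl]-1,3-dioxolane | C=CCOc1c(OC)cc(C2OCCO2)cc1OC | intermediate
5 | 4-formyl-2,6-dimethoxyphenyl pivalate | COc1cc(C=O)cc(OC)c1OC(=O)C(C)(C)C | intermediate
6 | [1-{4-(1,3-dioxolan-2-yl)-2,6-dimethoxyphenoxy}allyl]lithium (Z-configured, oxygen-chelated allyl anion) | C=CC([Li])Oc1c(OC)cc(C2OCCO2)cc1OC | intermediate (not isolated)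
7 | lithium [(Z)-3-{4-(1,3-dioxolan-2-yl)-2,6-dimethoxyphenoxy}allyl](methoxy)diisopinocampheylborate (Ipc from (+)-α-pinene) | [Li+].COc1cc(C2OCCO2)cc(OC)c1O/C=C\C[B-](OC)([C@@H]1C[C@@H]2C[C@@H](C2(C)C)[C@H]1C)[C@@H]1C[C@@H]2C[C@@H](C2(C)C)[C@H]1C | intermediate (not isolated)
8 | [(Z)-3-{4-(1,3-dioxolan-2-yl)-2,6-dimethoxyphenoxy}allyl]diisopinocampheylborane (Ipc from (+)-α-pinene) | COc1cc(C2OCCO2)cc(OC)c1O/C=C\CB([C@@H]1C[C@@H]2C[C@@H](C2(C)C)[C@H]1C)[C@@H]1C[C@@H]2C[C@@H](C2(C)C)[C@H]1C | intermediate (not isolated)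
9 | O-(diisopinocampheylboryl) ether of 10, (1R,2R) | COc1cc([C@@H](OB([C@@H]2C[C@@H]3C[C@@H](C3(C)C)[C@H]2C)[C@@H]2C[C@@H]3C[C@@H](C3(C)C)[C@H]2C)[C@@H](C=C)Oc2c(OC)cc(C3OCCO3)cc2OC)cc(OC)c1OC(=O)C(C)(C)C | intermediate (not isolated)
10 | 4-[(1R,2R)-2-{4-(1,3-dioxolan-2-yl)-2,6-dimethoxyphenoxy}-1-hydroxybut-3-en-1-yl]-2,6-dimethoxyphenyl pivalate | COc1cc([C@@H](O)[C@@H](C=C)Oc2c(OC)cc(C3OCCO3)cc2OC)cc(OC)c1OC(=O)C(C)(C)C | intermediate
11 | 4-[(1R,2S)-2-{4-(1,3-dioxolan-2-yl)-2,6-dimethoxyphenoxy}-1-hydroxy-3-oxopropyl]-2,6-dimethoxyphenyl pivalate (same spatial arrangement as 10; the descriptor at C-2 changes only because CHO outranks C-1) | COc1cc([C@@H](O)[C@@H](C=O)Oc2c(OC)cc(C3OCCO3)cc2OC)cc(OC)c1OC(=O)C(C)(C)C | intermediate (not isolated)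
12 | 4-[(1R,2R)-2-{4-(1,3-dioxolan-2-yl)-2,6-dimethoxyphenoxy}-1,3-dihydroxypropyl]-2,6-dimethoxyphenyl pivalate | COc1cc([C@@H](O)[C@@H](CO)Oc2c(OC)cc(C3OCCO3)cc2OC)cc(OC)c1OC(=O)C(C)(C)C | intermediate (not isolated)
13 | 4-[(1R,2R)-2-(4-formyl-2,6-dimethoxyphenoxy)-1,3-dihydroxypropyl]-2,6-dimethoxyphenyl pivalate | COc1cc([C@@H](O)[C@@H](CO)Oc2c(OC)cc(C=O)cc2OC)cc(OC)c1OC(=O)C(C)(C)C | intermediate
14 | ethyl (triphenylphosphoranylidene)acetate | CCOC(=O)C=P(c1ccccc1)(c1ccccc1)c1ccccc1 | starting material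
15 | ethyl (E)-3-{4-[(1R,2R)-1,3-dihydroxy-1-(3,5-dimethoxy-4-pivaloyloxyphenyl)propan-2-yloxy]-3,5-dimethoxyphenyl}acrylate | COc1cc([C@@H](O)[C@@H](CO)Oc2c(OC)cc(/C=C/C(=O)OCC)cc2OC)cc(OC)c1OC(=O)C(C)(C)C | intermediate (not isolated)
16 | (1R,2R)-1-(4-hydroxy-3,5-dimethoxyphenyl)-2-{4-[(E)-3-hydroxyprop-1-en-1-yl]-2,6-dimethoxyphenoxy}propane-1,3-diol | COc1cc([C@@H](O)[C@@H](CO)Oc2c(OC)cc(/C=C/CO)cc2OC)cc(OC)c1O | target

**Totals**
Total step count: 6. Longest linear sequence: 5 (steps 1, 2, 4, 5, 6).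

**Steps most likely to fail**

Step 4. s-BuLi may metalate ring B between the methoxy and acetal groups, BF3·OEt2 may open the acetal, and the ee with this bulky aryloxy group is untested. The fallback sets out from 1 and comes back at 8. Alkylate 1 with propargyl bromide (K2CO3, DMF) to 3,5-dimethoxy-4-(prop-2-yn-1-yloxy)benzaldehyde F1. Protect it with ethylene glycol and p-TsOH as 2-[3,5-dimethoxy-4-(prop-2-yn-1-yloxy)phenyl]-1,3-dioxolane F2. Isomerise with KOtBu (cat.) in THF to the aryloxyallene 2-[3,5-dimethoxy-4-(propa-1,2-dien-1-yloxy)phenyl]-1,3-dioxolane F3. Hydroborate the terminal double bond of F3 with (−)-Ipc2BH (from (+)-α-pinene) at −40 °C. Kinetic B–H delivery anti to the aryloxy group gives the (Z)-allylborane 8 with no organolithium and no BF3·OEt2; 8 is then combined with 5 as in step 4.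

Step 5. Ozone may attack the two electron-rich rings, and the transient aldehyde 11 may epimerise or cleave by retro-aldol. The fallback sets out from 10 and comes back at 12. Dihydroxylate the vinyl group (OsO4 cat., NMO, acetone/H2O) and isolate the triol 4-[2-{4-(1,3-dioxolan-2-yl)-2,6-dimethoxyphenoxy}-1,3,4-trihydroxybutyl]-2,6-dimethoxyphenyl pivalate F4 (C-1 and C-2 unchanged, C-3 epimers that converge). Cleave its terminal 1,2-diol with NaIO4 in THF/NaH2PO4/Na2HPO4 buffer at 0 °C to 11 and reduce at once with NaBH4 to 12. The dioxolane is then hydrolysed as in step 5.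

Step 6. The one-pot Wittig/i-Bu2AlH sequence runs on an unprotected diol with a large excess of aluminium hydride, and any (Z)-enoate is carried through. The fallback sets out from 13 and comes back at 16. Wittig reaction of 13 with (triphenylphosphoranylidene)acetaldehyde (toluene, 80 °C) gives the thermodynamically (E) enal 4-[(1R,2R)-2-{2,6-dimethoxy-4-[(E)-3-oxoprop-1-en-1-yl]phenoxy}-1,3-dihydroxypropyl]-2,6-dimethoxyphenyl pivalate F5. Luche reduction (NaBH4, CeCl3·7H2O, MeOH, 0 °C) gives the pivalate of the target, 4-[(1R,2R)-1,3-dihydroxy-2-{4-[(E)-3-hydroxyprop-1-en-1-yl]-2,6-dimethoxyphenoxy}propyl]-2,6-dimethoxyphenyl pivalate F6. Methanolysis of the aryl ester (NaOMe, MeOH, 0 °C → rt) gives 16.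

**Further compounds**
F1 | step 4 | 3,5-dimethoxy-4-(prop-2-yn-1-yloxy)benzaldehyde | C#CCOc1c(OC)cc(C=O)cc1OC
F2 | step 4 | 2-[3,5-dimethoxy-4-(prop-2-yn-1-yloxy)phenyl]-1,3-dioxolane | C#CCOc1c(OC)cc(C2OCCO2)cc1OC
F3 | step 4 | 2-[3,5-dimethoxy-4-(propa-1,2-dien-1-yloxy)phenyl]-1,3-dioxolane | C=C=COc1c(OC)cc(C2OCCO2)cc1OC
F4 | step 5 | 4-[2-{4-(1,3-dioxolan-2-yl)-2,6-dimethoxyphenoxy}-1,3,4-trihydroxybutyl]-2,6-dimethoxyphenyl pivalate (C-1, C-2 as in 10; C-3 epimer mixture) | COc1cc([C@@H](O)[C@@H](C(O)CO)Oc2c(OC)cc(C3OCCO3)cc2OC)cc(OC)c1OC(=O)C(C)(C)C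
F5 | step 6 | 4-[(1R,2R)-2-{2,6-dimethoxy-4-[(E)-3-oxoprop-1-en-1-yl]phenoxy}-1,3-dihydroxypropyl]-2,6-dimethoxyphenyl pivalate | COc1cc([C@@H](O)[C@@H](CO)Oc2c(OC)cc(/C=C/C=O)cc2OC)cc(OC)c1OC(=O)C(C)(C)C
F6 | step 6 | 4-[(1R,2R)-1,3-dihydroxy-2-{4-[(E)-3-hydroxyprop-1-en-1-yl]-2,6-dimethoxyphenoxy}propyl]-2,6-dimethoxyphenyl pivalate | COc1cc([C@@H](O)[C@@H](CO)Oc2c(OC)cc(/C=C/CO)cc2OC)cc(OC)c1OC(=O)C(C)(C)C
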